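The synthesis rests on a retro-Diels–Alder disconnection of the methylcyclohexene ring at the C-1(aroyl)–C-2(aryl) and C-5(H2)–C-6(resorcinyl) bonds that flank its C-3=C-4 alkene. One chiral-borate-templated [4+2] cycloaddition joins a 2′-hydroxychalcone and an (E)-1-aryl-3-methylbutadiene that already carries the finished cis-(2S,3R)-flavanonol ring system. It closes the last ring and sets its three stereocentres. The step exploits the ring alkene as retron and the phenol ortho to the aroyl carbonyl as a chelating handle for boron. The flavanonol comes from asymmetric arylation of a chromone and a cis-selective Moriarty oxidation, and travels as its base-stable dimethyl ketal.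

Key step: step 8

Remark on the chemistry: the hand of the chiral ligand of step 2 is assigned from the stereochemical model named in that step, and the enantiomeric ligand is used if the model fails; in step 8 the ligand enantiomer is chosen to deliver 17. Compounds 1, 3, 9, 12 and 13 are taken as catalogue chemicals. Cyclohexene numbering: C-1 aroyl, C-2 flavanonol-bearing aryl, C-3=C-4 alkene (methyl on C-4), C-5 CH2, C-6 resorcinol ring.

Step 1
Reactants: 1 7-hydroxy-4H-chromen-4-one
Product: 2 7-(benzyloxy)-4H-chromen-4-one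
Conditions: BnBr, K2CO3, DMF, 60 °C
Reagents that add atoms: benzyl bromide, BrCc1ccccc1
Why: Williamson etherification of the only acidic hydroxyl, with the chromone inert to carbonate.

Step 2
Reactants: 2 7-(benzyloxy)-4H-chromen-4-one; 3 [2-(benzyloxy)-5-bromophenyl]boronic acid
Product: 4 (2R)-7-(benzyloxy)-2-[2-(benzyloxy)-5-bromophenyl]-2,3-dihydro-4H-chromen-4-one
Conditions: [Rh(OH)(cod)]2 (3 mol %), (R)-MeO-F12-BIPHEP [(R)-(6,6′-dimethoxybiphenyl-2,2′-diyl)bis[bis(3,4,5-trifluorophenyl)phosphine], 6.6 mol %], 3 (3 equiv), toluene/H2O, 40 °C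
Reagents that add atoms: none
Why: Hayashi–Miyaura-type rhodium-catalysed asymmetric 1,4-addition of an arylboronic acid to a chromone, in which the electron-poor bisphosphine should make protonation of the rhodium enolate faster than its ring opening, the (R)-ligand is expected (by analogy with (R)-BINAP on cyclic enones) to deliver the aryl group to the face that gives the 2R centre, and the aryl bromide is inert to monovalent rhodium.

Step 3
Reactants: 4 (2R)-7-(benzyloxy)-2-[2-(benzyloxy)-5-bromophenyl]-2,3-dihydro-4H-chromen-4-one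
Product: 7 (2S,3R)-7-(benzyloxy)-2-[2-(benzyloxy)-5-bromophenyl]-4,4-dimethoxy-3,4-dihydro-2H-chromen-3-ol (2,3-cis), via trans-3-iodanyl flavanone 5 (not isolated), via 4-methoxy-3,4-epoxide 6 (not isolated)
Conditions: PhI(OAc)2 (1.2 equiv), KOH (4 equiv), MeOH, 0 °C to rt
Reagents that add atoms: methanol, CO
Why: Moriarty α-hydroxylation with trivalent iodine, in which the enolate is iodinated anti to the C-2 aryl group (5), methoxide adds to C-4 and the resulting alkoxide displaces iodobenzene with inversion to give epoxide 6, whose opening by methanol at C-4 leaves the C-3 oxygen cis to the aryl group and the ketone masked as a base-stable dimethyl ketal.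

Step 4
Reactants: 7 (2S,3R)-7-(benzyloxy)-2-[2-(benzyloxy)-5-bromophenyl]-4,4-dimethoxy-3,4-dihydro-2H-chromen-3-ol
Product: 8 (2S,3R)-3,7-bis(benzyloxy)-2-[2-(benzyloxy)-5-bromophenyl]-4,4-dimethoxy-3,4-dihydro-2H-chromene
Conditions: NaH, BnBr, n-Bu4NI (cat.), THF/DMF, 0 °C to rt
Reagents that add atoms: benzyl bromide, BrCc1ccccc1
Why: Williamson benzylation of the secondary alkoxide, safe for the cis relationship because the ketal leaves no enolisable or β-eliminable position.

Step 5
Reactants: 9 2-methylbut-1-en-3-yne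
Product: 10 4,4,5,5-tetramethyl-2-[(1E)-3-methylbuta-1,3-dien-1-yl]-1,3,2-dioxaborolane
Conditions: pinacolborane, Cp2Zr(H)Cl (5 mol %), Et3N (10 mol %), neat, 60 °C
Reagents that add atoms: pinacolborane, [H]B1OC(C)(C)C(C)(C)O1
Why: zirconium-catalysed syn-hydroboration of the terminal alkyne places boron at the terminus and should give the E-dienylboronate, the 1,1-disubstituted alkene being untouched.

Step 6
Reactants: 8 (2S,3R)-3,7-bis(benzyloxy)-2-[2-(benzyloxy)-5-bromophenyl]-4,4-dimethoxy-3,4-dihydro-2H-chromene; 10 4,4,5,5-tetramethyl-2-[(1E)-3-methylbuta-1,3-dien-1-yl]-1,3,2-dioxaborolane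
Product: 11 (2S,3R)-3,7-bis(benzyloxy)-2-{2-(benzyloxy)-5-[(1E)-3-methylbuta-1,3-dien-1-yl]phenyl}-4,4-dimethoxy-3,4-dihydro-2H-chromene
Conditions: Pd(dppf)Cl2 (5 mol %), K3PO4, 1,4-dioxane/H2O, 80 °C, BHT (trace)
Reagents that add atoms: none
Why: Suzuki–Miyaura coupling with retention of the E geometry, the ketal and benzyl ethers being stable to aqueous phosphate.

Step 7
Reactants: 12 1-[4-(benzyloxy)-2-hydroxyphenyl]ethan-1-one; 13 2,4-bis(benzyloxy)benzaldehyde
Product: 14 (2E)-1-[4-(benzyloxy)-2-hydroxyphenyl]-3-[2,4-bis(benzyloxy)phenyl]prop-2-en-1-one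
Conditions: KOH, EtOH/THF, rt; then dilute HCl
Reagents that add atoms: none
Why: Claisen–Schmidt aldol condensation, whose E1cB dehydration gives the E-enone and in which the hydrogen-bonded ortho-phenol needs no protection.

Step 8
Reactants: 14 (2E)-1-[4-(benzyloxy)-2-hydroxyphenyl]-3-[2,4-bis(benzyloxy)phenyl]prop-2-en-1-one; 11 (2S,3R)-3,7-bis(benzyloxy)-2-{2-(benzyloxy)-5-[(1E)-3-methylbuta-1,3-dien-1-yl]phenyl}-4,4-dimethoxy-3,4-dihydro-2H-chromene
Product: 17 {(1R,2R,6S)-6-[2,4-bis(benzyloxy)phenyl]-2-{4-(benzyloxy)-3-[(2S,3R)-3,7-bis(benzyloxy)-4,4-dimethoxy-3,4-dihydro-2H-chromen-2-yl]phenyl}-4-methylcyclohex-3-en-1-yl}[4-(benzyloxy)-2-hydroxyphenyl]methanone, via chalcone borate chelate 15 (not isolated), via adduct borate chelate 16 (not isolated)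
Conditions: VANOL, B(OPh)3 (1.2 equiv each; the enantiomer of VANOL that gives the 1R,2R,6S ring), toluene, 80 °C then vacuum; 14, CH2Cl2, rt; 11 (1.5 equiv), rt to 40 °C; aq. NaHCO3
Reagents that add atoms: none
Why: Chalcone 14 displaces phenol from the VANOL borate to give the tetracoordinate chelate 15 (phenolate and carbonyl oxygen on boron), which lowers the LUMO of the s-cis enone and holds it in a chiral pocket; diene 11 then adds in a concerted but strongly asynchronous [4+2] cycloaddition (CH2 terminus to the β-carbon first), closing the six-membered ring suprafacially on both partners through the C-1–C-2 and C-5–C-6 bonds, and work-up hydrolyses borate 16. The closest known reaction type is the chiral-borate-promoted asymmetric Diels–Alder reaction of 2′-hydroxychalcones with 1-aryl-3-methylbutadienes. Regiochemistry (aroyl carbon next to the aryl-bearing carbon) follows from the push of the para-benzyloxyaryl and methyl groups of the diene and the pull of the chelated carbonyl. The E geometry of the enone fixes the trans relation of C-1 and C-6; in the chelate model the ligand places one aryl wall beside the carbonyl oxygen and shields that enone face, so that with the chosen enantiomer C-1 and C-6 should become R and S; and the exo orientation of the chelated aroyl group (resorcinol ring under the diene) together with the E diene sets C-2 as R, trans to the aroyl group. The step therefore needs exo selectivity, which rests only on the bulk of the spiro-borate and the weak secondary overlap in so polarised a transition state and is the least secure element; the remote flavanonol centres should exert no influence, and the ketal, the benzyl ethers and the diene should tolerate the mild aprotic Lewis acid.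

Step 9
Reactants: 17 {(1R,2R,6S)-6-[2,4-bis(benzyloxy)phenyl]-2-{4-(benzyloxy)-3-[(2S,3R)-3,7-bis(benzyloxy)-4,4-dimethoxy-3,4-dihydro-2H-chromen-2-yl]phenyl}-4-methylcyclohex-3-en-1-yl}[4-(benzyloxy)-2-hydroxyphenyl]methanone
Product: 18 [(1R,2R,6S)-6-(2,4-dihydroxyphenyl)-2-{4-hydroxy-3-[(2S,3R)-3,7-dihydroxy-4-oxo-3,4-dihydro-2H-chromen-2-yl]phenyl}-4-methylcyclohex-3-en-1-yl](2,4-dihydroxyphenyl)methanone
Conditions: BCl3 (1 M in CH2Cl2, excess), pentamethylbenzene, CH2Cl2, −78 to −40 °C; MeOH, then H2O/THF, 0 °C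
Reagents that add atoms: water, O
Why: BCl3 cleaves all six benzyl ethers by ionisation while pentamethylbenzene traps the benzyl cations (Friedel–Crafts), so that neither the alkene nor the resorcinol rings are benzylated; the same Lewis acid opens the dimethyl ketal, which is hydrolysed to the ketone on aqueous work-up, and at low temperature without base neither C-2 nor C-3 of the cis-flavanonol should epimerise.

Compound list
1 | 7-hydroxy-4H-chromen-4-one | O=c1ccoc2cc(O)ccc12 | starting material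
2 | 7-(benzyloxy)-4H-chromen-4-one | O=c1ccoc2cc(OCc3ccccc3)ccc12 | intermediate
3 | [2-(benzyloxy)-5-bromophenyl]boronic acid | OB(O)c1cc(Br)ccc1OCc1ccccc1 | starting material
4 | (2R)-7-(benzyloxy)-2-[2-(benzyloxy)-5-bromophenyl]-2,3-dihydro-4H-chromen-4-one | Brc1ccc(OCc2ccccc2)c(c1)[C@@H]1Oc2cc(OCc3ccccc3)ccc2C(=O)C1 | intermediate
5 | (2S,3S)-7-(benzyloxy)-2-[2-(benzyloxy)-5-bromophenyl]-3-[methoxy(phenyl)iodanyl]-2,3-dihydro-4H-chromen-4-one (iodine trans to the aryl group) | Brc1ccc(OCc2ccccc2)c(c1)[C@@H]1Oc2cc(OCc3ccccc3)ccc2C(=O)[C@H]1I(OC)c1ccccc1 | intermediate (not isolated)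
6 | (2S,3R,4S)-7-(benzyloxy)-2-[2-(benzyloxy)-5-bromophenyl]-3,4-epoxy-4-methoxychromane (epoxide oxygen cis to the aryl group) | Brc1ccc(OCc2ccccc2)c(c1)[C@@H]1Oc2cc(OCc3ccccc3)ccc2[C@]2(OC)O[C@H]12 | intermediate (not isolated)
7 | (2S,3R)-7-(benzyloxy)-2-[2-(benzyloxy)-5-bromophenyl]-4,4-dimethoxy-3,4-dihydro-2H-chromen-3-ol (2,3-cis) | Brc1ccc(OCc2ccccc2)c(c1)[C@@H]1Oc2cc(OCc3ccccc3)ccc2C(OC)(OC)[C@@H]1O | intermediate
8 | (2S,3R)-3,7-bis(benzyloxy)-2-[2-(benzyloxy)-5-bromophenyl]-4,4-dimethoxy-3,4-dihydro-2H-chromene | Brc1ccc(OCc2ccccc2)c(c1)[C@@H]1Oc2cc(OCc3ccccc3)ccc2C(OC)(OC)[C@@H]1OCc1ccccc1 | intermediate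
9 | 2-methylbut-1-en-3-yne | C=C(C)C#C | starting material
10 | 4,4,5,5-tetramethyl-2-[(1E)-3-methylbuta-1,3-dien-1-yl]-1,3,2-dioxaborolane | CC(=C)/C=C/B1OC(C)(C)C(C)(C)O1 | intermediate
11 | (2S,3R)-3,7-bis(benzyloxy)-2-{2-(benzyloxy)-5-[(1E)-3-methylbuta-1,3-dien-1-yl]phenyl}-4,4-dimethoxy-3,4-dihydro-2H-chromene | C=C(C)/C=C/c1ccc(OCc2ccccc2)c(c1)[C@@H]1Oc2cc(OCc3ccccc3)ccc2C(OC)(OC)[C@@H]1OCc1ccccc1 | intermediate
12 | 1-[4-(benzyloxy)-2-hydroxyphenyl]ethan-1-one | CC(=O)c1ccc(OCc2ccccc2)cc1O | starting material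
13 | 2,4-bis(benzyloxy)benzaldehyde | O=Cc1ccc(OCc2ccccc2)cc1OCc1ccccc1 | starting material
14 | (2E)-1-[4-(benzyloxy)-2-hydroxyphenyl]-3-[2,4-bis(benzyloxy)phenyl]prop-2-en-1-one | O=C(/C=C/c1ccc(OCc2ccccc2)cc1OCc1ccccc1)c1ccc(OCc2ccccc2)cc1O | intermediate
15 | spiro-borate chelate of 14 with VANOL: boron bound to the 2′-phenolate oxygen, the carbonyl oxygen and both VANOL oxygens (axial configuration not encoded in the SMILES) | [O+]1=C(/C=C/c2ccc(OCc3ccccc3)cc2OCc2ccccc2)c2ccc(OCc3ccccc3)cc2O[B-]14Oc2c(c(-c3ccccc3)cc3ccccc23)-c2c(O4)c3ccccc3cc2-c2ccccc2 | intermediate (not isolated)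
16 | the same spiro-borate chelate of cycloadduct 17, ring carbons (1R,2R,6S) (axial configuration not encoded in the SMILES) | CC1=C[C@@H](c2ccc(OCc3ccccc3)c([C@@H]3Oc4cc(OCc5ccccc5)ccc4C(OC)(OC)[C@@H]3OCc3ccccc3)c2)[C@H](C2=[O+][B-]3(Oc4c(c(-c5ccccc5)cc5ccccc45)-c4c(O3)c5ccccc5cc4-c4ccccc4)Oc3cc(OCc4ccccc4)ccc23)[C@@H](c2ccc(OCc3ccccc3)cc2OCc2ccccc2)C1 | intermediate (not isolated)
17 | {(1R,2R,6S)-6-[2,4-bis(benzyloxy)phenyl]-2-{4-(benzyloxy)-3-[(2S,3R)-3,7-bis(benzyloxy)-4,4-dimethoxy-3,4-dihydro-2H-chromen-2-yl]phenyl}-4-methylcyclohex-3-en-1-yl}[4-(benzyloxy)-2-hydroxyphenyl]methanone (all-trans ring) | CC1=C[C@@H](c2ccc(OCc3ccccc3)c([C@@H]3Oc4cc(OCc5ccccc5)ccc4C(OC)(OC)[C@@H]3OCc3ccccc3)c2)[C@H](C(=O)c2ccc(OCc3ccccc3)cc2O)[C@@H](c2ccc(OCc3ccccc3)cc2OCc2ccccc2)C1 | intermediate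
18 | [(1R,2R,6S)-6-(2,4-dihydroxyphenyl)-2-{4-hydroxy-3-[(2S,3R)-3,7-dihydroxy-4-oxo-3,4-dihydro-2H-chromen-2-yl]phenyl}-4-methylcyclohex-3-en-1-yl](2,4-dihydroxyphenyl)methanone (CNP0219853.2) | CC1=C[C@@H](c2ccc(O)c([C@@H]3Oc4cc(O)ccc4C(=O)[C@@H]3O)c2)[C@H](C(=O)c2ccc(O)cc2O)[C@@H](c2ccc(O)cc2O)C1 | target

Total step count: 9. Longest linear sequence: 7 steps (steps 1, 2, 3, 4, 6, 8, 9). Steps 5 and 7 are single-step side branches.

Steps most likely to fail

Step 8. The endo mode (aroyl group under the diene) may compete and would give the ring isomer with C-1 and C-2 cis. This cannot be corrected later, because C-2 and C-6 are not epimerisable. Shielding of one enone face may also be incomplete, and the electron-rich diene may oligomerise under the Lewis acid. Fallback: reagent control is given up for separation. Setting out from 11 and 14, the two partners are heated without any promoter (toluene, sealed tube, about 110 °C, BHT) in a purely thermal Diels–Alder reaction. Because 11 is a single enantiomer, the endo and exo adducts of both ring configurations form as diastereomers. The all-trans (1R,2R,6S) isomer is isolated by preparative HPLC, and the route is rejoined at 17. No new compound is made.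

Step 3. Retro-oxa-Michael opening of the flavanone enolate in methanolic KOH may erode the C-2 configuration or divert material to chalcone-derived products before the iodane traps the enolate. Fallback, from 4 back to 7, avoiding any free enolate:
- Soft enolisation (TMSOTf, Et3N, CH2Cl2, 0 °C) should give the silyl enol ether F1.
- Rubottom oxidation with dimethyldioxirane and mild acid work-up should give the trans-3-hydroxyflavanone F2, the oxidant approaching anti to the aryl group.
- Mitsunobu inversion at C-3 (PPh3, DIAD, 4-nitrobenzoic acid, THF) should give the cis 4-nitrobenzoate F3.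
- Ketalisation (HC(OMe)3, MeOH, TsOH) should give the ester ketal F4.
- Methanolysis (K2CO3, MeOH), harmless now that the ketone is masked, returns 7.

Step 9. The Lewis acid may ionise the benzylic C-2–O-1 bond of the flavanonol (epimerisation or ring opening), HCl may add to the trisubstituted alkene, and the secondary benzyl ether may be cleaved incompletely. Fallback, from 17 to 18, with the two tasks separated and the cleavage made reductive:
- The ketal is hydrolysed first (PPTS, acetone/H2O, rt) to the hexa-O-benzyl ketone F5.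
- The benzyl ethers are then removed by transfer hydrogenolysis (Pd(OH)2 on carbon, 1,4-cyclohexadiene, EtOAc/EtOH, rt), which should be stopped before the ring alkene is reduced, to give 18.

Further compounds
F0 | step 8 | none | none
F1 | step 3 | (2R)-7-(benzyloxy)-2-[2-(benzyloxy)-5-bromophenyl]-4-[(trimethylsilyl)oxy]-2H-chromene | Brc1ccc(OCc2ccccc2)c(c1)[C@@H]1Oc2cc(OCc3ccccc3)ccc2C(O[Si](C)(C)C)=C1
F2 | step 3 | (2S,3S)-7-(benzyloxy)-2-[2-(benzyloxy)-5-bromophenyl]-3-hydroxy-2,3-dihydro-4H-chromen-4-one (2,3-trans) | Brc1ccc(OCc2ccccc2)c(c1)[C@@H]1Oc2cc(OCc3ccccc3)ccc2C(=O)[C@H]1O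
F3 | step 3 | (2S,3R)-7-(benzyloxy)-2-[2-(benzyloxy)-5-bromophenyl]-4-oxo-3,4-dihydro-2H-chromen-3-yl 4-nitrobenzoate (2,3-cis) | Brc1ccc(OCc2ccccc2)c(c1)[C@@H]1Oc2cc(OCc3ccccc3)ccc2C(=O)[C@@H]1OC(=O)c1ccc(cc1)[N+](=O)[O-]
F4 | step 3 | (2S,3R)-7-(benzyloxy)-2-[2-(benzyloxy)-5-bromophenyl]-4,4-dimethoxy-3,4-dihydro-2H-chromen-3-yl 4-nitrobenzoate | Brc1ccc(OCc2ccccc2)c(c1)[C@@H]1Oc2cc(OCc3ccccc3)ccc2C(OC)(OC)[C@@H]1OC(=O)c1ccc(cc1)[N+](=O)[O-]
F5 | step 9 | {(1R,2R,6S)-6-[2,4-bis(benzyloxy)phenyl]-2-{4-(benzyloxy)-3-[(2S,3R)-3,7-bis(benzyloxy)-4-oxo-3,4-dihydro-2H-chromen-2-yl]phenyl}-4-methylcyclohex-3-en-1-yl}[4-(benzyloxy)-2-hydroxyphenyl]methanone | CC1=C[C@@H](c2ccc(OCc3ccccc3)c([C@@H]3Oc4cc(OCc5ccccc5)ccc4C(=O)[C@@H]3OCc3ccccc3)c2)[C@H](C(=O)c2ccc(OCc3ccccc3)cc2O)[C@@H](c2ccc(OCc3ccccc3)cc2OCc2ccccc2)C1
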